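**Retrosynthetic overview**
- The target is the C2-hydroxymethyl (E)-p-coumarate of (+)-isolariciresinol, (1S,2R,3R), all-trans. Last disconnections: global desilylation, then Steglich esterification of the C2-CH2OH of a tris-silylated core with O-silyl p-coumaric acid.
- The two CH2OH groups are told apart through a trans-fused aryltetralin γ-lactone with its carbonyl on C2: Weinreb ring-opening, silylation of the liberated C3-CH2OH, reduction of the amide to C2-CH2OH.
- The carbocycle (second ring formed) closes by Friedel–Crafts bond formation C1–C8a from a benzylic carbinol. That carbinol comes from the key C1–C2 bond: an intermolecular aldol of the lithium enolate of an (R)-β-benzyl-γ-butyrolactone with O-silylvanillin.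
- The butyrolactone (first ring formed) comes from Evans alkylation of the dihydroferulic acid imide of (S)-4-benzyloxazolidin-2-one with tert-butyl bromoacetate (sets C3), LiBH4 cleavage and lactonisation.
- Ring order: γ-lactone, then tetralin carbocycle, then the lactone is opened. Stereo relay: C3 (auxiliary) → C2 (aldol, trans) → C1 (cyclisation, trans).

Abbreviation: TBS = tert-butyldimethylsilyl; OTBS = its ether. Tetralin numbering is used for the carbocycle (C1 aryl-bearing, C2, C3, C4 = benzylic CH2).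
Assumption: enolates, the mixed anhydride and the silyl esters that exist before the next reagent is added are numbered as non-isolated intermediates; metal alkoxides that are only quenched on work-up are not.

**Route**

Step 1
Reactants: 1 ferulic acid, (E)-3-(4-hydroxy-3-methoxyphenyl)prop-2-enoic acid
Product: 2 dihydroferulic acid, 3-(4-hydroxy-3-methoxyphenyl)propanoic acid
Conditions: H2 (1 atm), 10% Pd/C, MeOH, rt
Reagents that add atoms: none
Why: Heterogeneous catalytic hydrogenation saturates only the conjugated C=C; arene, phenol and acid are untouched.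

Step 2
Reactants: 2 dihydroferulic acid
Product: 4 3-[4-(OTBS)-3-methoxyphenyl]propanoic acid, via silyl ester 3 (not isolated)
Conditions: TBSCl (2.5 equiv), imidazole (5 equiv), DMF, rt; then AcOH/THF/H2O (3:1:1), rt
Reagents that add atoms: tert-butyldimethylsilyl chloride (TBSCl), CC(C)(C)[Si](C)(C)Cl
Why: Exhaustive silylation followed by selective hydrolysis of the labile silyl ester; the aryl silyl ether is stable to aqueous acetic acid.

Step 3
Reactants: 4 3-[4-(OTBS)-3-methoxyphenyl]propanoic acid; 5 (S)-4-benzyloxazolidin-2-one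
Product: 7 (S)-4-benzyl-3-{3-[4-(OTBS)-3-methoxyphenyl]propanoyl}oxazolidin-2-one, via mixed pivalic anhydride 6 (not isolated)
Conditions: PivCl (1.05 equiv), Et3N (2.5 equiv), THF, −20 °C; then LiCl (1.1 equiv), 5, −20 °C → rt
Reagents that add atoms: none
Why: N-acylation through the mixed anhydride; the LiCl/Et3N-activated oxazolidinone attacks the unhindered carbonyl, under conditions mild enough for the aryl silyl ether.

Step 4
Reactants: 7 N-acyl oxazolidinone
Product: 9 tert-butyl (3R)-4-[(4S)-4-benzyl-2-oxooxazolidin-3-yl]-3-[4-(OTBS)-3-methoxybenzyl]-4-oxobutanoate, via sodium Z-enolate 8 (not isolated)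
Conditions: NaN(SiMe3)2 (1.1 equiv), THF, −78 °C, 45 min; BrCH2CO2tBu (2 equiv), −78 → −45 °C
Reagents that add atoms: tert-butyl bromoacetate, CC(C)(C)OC(=O)CBr
Why: Evans asymmetric alkylation; the chelated Z-enolate is alkylated on the face opposite the C4 benzyl of the (S)-auxiliary, which gives the (R) centre (future C3) with dr typically above 95:5.

Step 5
Reactants: 9 alkylated imide
Product: 10 tert-butyl (3R)-4-hydroxy-3-[4-(OTBS)-3-methoxybenzyl]butanoate
Conditions: LiBH4 (1.5 equiv), MeOH (1.5 equiv), THF, 0 °C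
Reagents that add atoms: none
Why: Reductive cleavage of the activated imide carbonyl to the primary alcohol; the tert-butyl ester is inert to LiBH4 at 0 °C, the stereocentre is not enolised and auxiliary 5 is recovered.

Step 6
Reactants: 10 hydroxy tert-butyl ester
Product: 11 (4R)-4-[4-(OTBS)-3-methoxybenzyl]oxolan-2-one
Conditions: p-TsOH·H2O (10 mol %), toluene, 80 °C
Reagents that add atoms: none
Why: Acid-catalysed lactonisation (intramolecular transesterification to the five-membered ring) with loss of tert-butanol; the stereocentre is not involved.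

Step 7
Reactants: 12 vanillin
Product: 13 4-(OTBS)-3-methoxybenzaldehyde
Conditions: TBSCl (1.2 equiv), imidazole (2 equiv), CH2Cl2, rt
Reagents that add atoms: tert-butyldimethylsilyl chloride (TBSCl), CC(C)(C)[Si](C)(C)Cl
Why: Standard phenol silylation; this masks the acidic OH that would quench the enolate in the next step.

Step 8
Reactants: 11 (R)-butyrolactone; 13 O-silylvanillin
Product: 15 (3S,4R)-3-{hydroxy[4-(OTBS)-3-methoxyphenyl]methyl}-4-[4-(OTBS)-3-methoxybenzyl]oxolan-2-one (both carbinol epimers), via lithium enolate 14 (not isolated)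
Conditions: LiN(iPr)2 (1.05 equiv, commercial solution), THF, −78 °C, 45 min; then 13, −78 °C, 1 h; AcOH quench at −78 °C
Reagents that add atoms: none
Why: Intermolecular aldol addition forming C1–C2; the enolate of the β-substituted butyrolactone is attacked anti to the C4 benzyl group, which sets the trans-3,4 lactone (future C2). The carbinol epimers are not separated because that centre is ionised in the next step.

Step 9
Reactants: 15 aldol adduct
Product: 16 (3aR,9S,9aR)-7-(OTBS)-9-[4-(OTBS)-3-methoxyphenyl]-6-methoxy-3a,4,9,9a-tetrahydronaphtho[2,3-c]furan-1(3H)-one (tetralin numbering 1S,2R,3R)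
Conditions: TFA (10 equiv), CH2Cl2, 0 °C → rt, 2 h
Reagents that add atoms: none
Why: Intramolecular Friedel–Crafts alkylation; the para-silyloxy-stabilised benzylic cation from either epimer is trapped para to the methoxy group of the benzyl ring. The aryl group takes the pseudo-equatorial position trans to C2, the same outcome as in the cyclisation of podorhizol-type hydroxy lactones, so C1 is set as S.

Step 10
Reactants: 16 trans,trans aryltetralin lactone
Product: 17 (1S,2R,3R)-7-(OTBS)-1-[4-(OTBS)-3-methoxyphenyl]-3-(hydroxymethyl)-N,6-dimethoxy-N-methyl-1,2,3,4-tetrahydronaphthalene-2-carboxamide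
Conditions: MeNH(OMe)·HCl (3 equiv), AlMe3 (3 equiv), CH2Cl2, 0 °C → rt; aq. KNaC4H4O6 (potassium sodium tartrate) work-up; crude used at once
Reagents that add atoms: N,O-dimethylhydroxylamine hydrochloride, CNOC.Cl
Why: Weinreb aminolysis of the strained trans-fused lactone by the aluminium amide; it frees only the C3-CH2OH and leaves C2 at the carboxyl oxidation level, so the two arms are differentiated chemically.

Step 11
Reactants: 17 hydroxy Weinreb amide
Product: 18 (1S,2R,3R)-7-(OTBS)-1-[4-(OTBS)-3-methoxyphenyl]-3-(TBSO-methyl)-N,6-dimethoxy-N-methyl-1,2,3,4-tetrahydronaphthalene-2-carboxamide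
Conditions: TBSCl (1.5 equiv), imidazole (3 equiv), DMF, 0 °C → rt
Reagents that add atoms: tert-butyldimethylsilyl chloride (TBSCl), CC(C)(C)[Si](C)(C)Cl
Why: Silylation of the primary alcohol is fast and blocks relactonisation.

Step 12
Reactants: 18 silylated Weinreb amide
Product: 19 (1S,2R,3R)-7-(OTBS)-1-[4-(OTBS)-3-methoxyphenyl]-3-(TBSO-methyl)-6-methoxy-1,2,3,4-tetrahydronaphthalene-2-carbaldehyde
Conditions: iBu2AlH (2.2 equiv), THF, −78 °C; aq. KNaC4H4O6 work-up
Reagents that add atoms: none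
Why: Weinreb amide reduction stops at the chelated tetrahedral aluminium adduct and releases the aldehyde on work-up; C2 already carries its substituent equatorially (all-trans), so there is no driving force for epimerisation.

Step 13
Reactants: 19 aldehyde
Product: 20 {(1S,2R,3R)-7-(OTBS)-1-[4-(OTBS)-3-methoxyphenyl]-3-(TBSO-methyl)-6-methoxy-1,2,3,4-tetrahydronaphthalen-2-yl}methanol
Conditions: NaBH4 (1.5 equiv), EtOH/THF, 0 °C
Reagents that add atoms: none
Why: Chemoselective hydride reduction of the aldehyde to the C2-CH2OH; silyl ethers are untouched at 0 °C.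

Step 14
Reactants: 21 p-coumaric acid, (E)-3-(4-hydroxyphenyl)prop-2-enoic acid
Product: 23 (E)-3-[4-(OTBS)phenyl]prop-2-enoic acid, via silyl ester 22 (not isolated)
Conditions: TBSCl (2.5 equiv), imidazole (5 equiv), DMF, rt; then AcOH/THF/H2O (3:1:1), rt
Reagents that add atoms: tert-butyldimethylsilyl chloride (TBSCl), CC(C)(C)[Si](C)(C)Cl
Why: Same bis-silylation and selective silyl ester hydrolysis as in step 2; the E-alkene is unaffected.

Step 15
Reactants: 20 primary alcohol; 23 O-silyl p-coumaric acid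
Product: 24 {(1S,2R,3R)-7-(OTBS)-1-[4-(OTBS)-3-methoxyphenyl]-3-(TBSO-methyl)-6-methoxy-1,2,3,4-tetrahydronaphthalen-2-yl}methyl (E)-3-[4-(OTBS)phenyl]prop-2-enoate
Conditions: DCC (1.5 equiv), DMAP (0.2 equiv), CH2Cl2, 0 °C → rt
Reagents that add atoms: none
Why: Steglich esterification of the only free hydroxyl; the masked phenols cannot compete and the alkene geometry is retained.

Step 16
Reactants: 24 tetrasilylated ester
Product: 25 target, {(1S,2R,3R)-7-hydroxy-1-(4-hydroxy-3-methoxyphenyl)-3-(hydroxymethyl)-6-methoxy-1,2,3,4-tetrahydronaphthalen-2-yl}methyl (E)-3-(4-hydroxyphenyl)prop-2-enoate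
Conditions: Bu4NF (6 equiv), AcOH (6 equiv), THF, 0 °C → rt
Reagents that add atoms: none
Why: Acetic acid-buffered fluoride desilylation removes the three aryl and one alkyl silyl ethers without hydrolysing, isomerising or migrating the cinnamate ester.

**Compound list**
1 | ferulic acid | COc1cc(/C=C/C(=O)O)ccc1O | starting material
2 | dihydroferulic acid | COc1cc(CCC(=O)O)ccc1O | intermediate
3 | TBS 3-[4-(OTBS)-3-methoxyphenyl]propanoate | COc1cc(CCC(=O)O[Si](C)(C)C(C)(C)C)ccc1O[Si](C)(C)C(C)(C)C | intermediate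
4 | 3-[4-(OTBS)-3-methoxyphenyl]propanoic acid | COc1cc(CCC(=O)O)ccc1O[Si](C)(C)C(C)(C)C | intermediate
5 | (S)-4-benzyloxazolidin-2-one | O=C1N[C@@H](Cc2ccccc2)CO1 | starting material
6 | mixed anhydride of 4 and pivalic acid | COc1cc(CCC(=O)OC(=O)C(C)(C)C)ccc1O[Si](C)(C)C(C)(C)C | intermediate
7 | (S)-4-benzyl-3-{3-[4-(OTBS)-3-methoxyphenyl]propanoyl}oxazolidin-2-one | COc1cc(CCC(=O)N2[C@@H](Cc3ccccc3)COC2=O)ccc1O[Si](C)(C)C(C)(C)C | intermediate
8 | sodium (Z)-enolate of 7 | COc1cc(C/C=C(\[O-])N2[C@@H](Cc3ccccc3)COC2=O)ccc1O[Si](C)(C)C(C)(C)C.[Na+] | intermediate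
9 | tert-butyl (3R)-4-[(4S)-4-benzyl-2-oxooxazolidin-3-yl]-3-[4-(OTBS)-3-methoxybenzyl]-4-oxobutanoate | COc1cc(C[C@H](CC(=O)OC(C)(C)C)C(=O)N2[C@@H](Cc3ccccc3)COC2=O)ccc1O[Si](C)(C)C(C)(C)C | intermediate
10 | tert-butyl (3R)-4-hydroxy-3-[4-(OTBS)-3-methoxybenzyl]butanoate | COc1cc(C[C@H](CC(=O)OC(C)(C)C)CO)ccc1O[Si](C)(C)C(C)(C)C | intermediate
11 | (4R)-4-[4-(OTBS)-3-methoxybenzyl]oxolan-2-one | COc1cc(C[C@H]2COC(=O)C2)ccc1O[Si](C)(C)C(C)(C)C | intermediate
12 | vanillin | COc1cc(C=O)ccc1O | starting material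
13 | 4-(OTBS)-3-methoxybenzaldehyde | COc1cc(C=O)ccc1O[Si](C)(C)C(C)(C)C | intermediate
14 | lithium enolate of 11 | COc1cc(C[C@H]2COC([O-])=C2)ccc1O[Si](C)(C)C(C)(C)C.[Li+] | intermediate
15 | (3S,4R)-3-{hydroxy[4-(OTBS)-3-methoxyphenyl]methyl}-4-[4-(OTBS)-3-methoxybenzyl]oxolan-2-one, carbinol epimer mixture | COc1cc(C(O)[C@H]2C(=O)OC[C@@H]2Cc2ccc(O[Si](C)(C)C(C)(C)C)c(OC)c2)ccc1O[Si](C)(C)C(C)(C)C | intermediate
16 | (3aR,9S,9aR)-7-(OTBS)-9-[4-(OTBS)-3-methoxyphenyl]-6-methoxy-3a,4,9,9a-tetrahydronaphtho[2,3-c]furan-1(3H)-one | COc1cc([C@H]2c3cc(O[Si](C)(C)C(C)(C)C)c(OC)cc3C[C@H]3COC(=O)[C@H]23)ccc1O[Si](C)(C)C(C)(C)C | intermediate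
17 | (1S,2R,3R) hydroxy Weinreb amide (C2 = C(O)N(OMe)Me, C3 = CH2OH) | COc1cc([C@H]2c3cc(O[Si](C)(C)C(C)(C)C)c(OC)cc3C[C@@H](CO)[C@@H]2C(=O)N(C)OC)ccc1O[Si](C)(C)C(C)(C)C | intermediate
18 | (1S,2R,3R) silylated Weinreb amide (C3 = CH2OTBS) | COc1cc([C@H]2c3cc(O[Si](C)(C)C(C)(C)C)c(OC)cc3C[C@@H](CO[Si](C)(C)C(C)(C)C)[C@@H]2C(=O)N(C)OC)ccc1O[Si](C)(C)C(C)(C)C | intermediate
19 | (1S,2R,3R) 2-carbaldehyde (C3 = CH2OTBS) | COc1cc([C@H]2c3cc(O[Si](C)(C)C(C)(C)C)c(OC)cc3C[C@@H](CO[Si](C)(C)C(C)(C)C)[C@@H]2C=O)ccc1O[Si](C)(C)C(C)(C)C | intermediate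
20 | (1S,2R,3R) 2-hydroxymethyl compound (C3 = CH2OTBS) | COc1cc([C@H]2c3cc(O[Si](C)(C)C(C)(C)C)c(OC)cc3C[C@@H](CO[Si](C)(C)C(C)(C)C)[C@@H]2CO)ccc1O[Si](C)(C)C(C)(C)C | intermediate
21 | p-coumaric acid | O=C(O)/C=C/c1ccc(O)cc1 | starting material
22 | TBS (E)-3-[4-(OTBS)phenyl]prop-2-enoate | CC(C)(C)[Si](C)(C)OC(=O)/C=C/c1ccc(O[Si](C)(C)C(C)(C)C)cc1 | intermediate
23 | (E)-3-[4-(OTBS)phenyl]prop-2-enoic acid | O=C(O)/C=C/c1ccc(O[Si](C)(C)C(C)(C)C)cc1 | intermediate
24 | tetrasilylated target ester | COc1cc([C@H]2c3cc(O[Si](C)(C)C(C)(C)C)c(OC)cc3C[C@@H](CO[Si](C)(C)C(C)(C)C)[C@@H]2COC(=O)/C=C/c2ccc(O[Si](C)(C)C(C)(C)C)cc2)ccc1O[Si](C)(C)C(C)(C)C | intermediate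
25 | CNP0403384.1, (+)-isolariciresinol C2-hydroxymethyl (E)-p-coumarate | COc1cc([C@H]2c3cc(O)c(OC)cc3C[C@@H](CO)[C@@H]2COC(=O)/C=C/c2ccc(O)cc2)ccc1O | target

**Totals**
Total steps: 16. Longest linear sequence: 14 steps (1–6, 8–13, 15, 16, from ferulic acid).

**Steps most likely to fail, with fallbacks**

Step 9 (cationic cyclisation; risks are dehydration to the benzylidene lactone, partial loss of aryl silyl groups, sluggish closure). The fallback sets out from 15 and comes back at 16. Both aryl silyl ethers are removed with KHF2 in MeOH at rt to give (3S,4R)-3-[hydroxy(4-hydroxy-3-methoxyphenyl)methyl]-4-(4-hydroxy-3-methoxybenzyl)oxolan-2-one F1. With a free para-phenol the carbinol ionises through a p-quinone methide under much milder acid (TFA 1–2 equiv, CH2Cl2, 0 °C), and the free guaiacol ring is a better nucleophile. This closes to (3aR,9S,9aR)-7-hydroxy-9-(4-hydroxy-3-methoxyphenyl)-6-methoxy-3a,4,9,9a-tetrahydronaphtho[2,3-c]furan-1(3H)-one F2. Both phenols are then re-silylated (TBSCl, imidazole, DMF) to give 16.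

Step 10 (Weinreb opening; risks are incomplete opening of the hindered carbonyl and relactonisation of 17 before silylation). The fallback sets out from 16 and comes back at 20, bypassing 17–19. The lactone is reduced with LiBH4 in THF at rt to {(1S,2R,3R)-7-(OTBS)-1-[4-(OTBS)-3-methoxyphenyl]-6-methoxy-1,2,3,4-tetrahydronaphthalene-2,3-diyl}dimethanol F3. The two primary alcohols are then differentiated sterically: TBSCl (1.05 equiv), imidazole, CH2Cl2, −20 °C should favour the C3-CH2OH, because the C2-CH2OH is flanked by the C1 aryl group. Chromatography gives 20; the regioisomer and bis-ether can be desilylated and recycled. The selectivity is expected but not guaranteed.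

Step 16 (global desilylation; risks are acyl migration from the C2 arm to the freed C3-CH2OH, or ester loss under basic fluoride). The fallback sets out from 24 and comes back at 25 by unmasking in two chemoselective stages. KHF2 in MeOH at rt cleaves only the three phenolic silyl ethers to give {(1S,2R,3R)-7-hydroxy-1-(4-hydroxy-3-methoxyphenyl)-3-(TBSO-methyl)-6-methoxy-1,2,3,4-tetrahydronaphthalen-2-yl}methyl (E)-3-(4-hydroxyphenyl)prop-2-enoate F4. The primary silyl ether is then removed under acid (aq. HF, MeCN, 0 °C), where acyl migration is not expected, to give 25.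

**Further compounds**
F1 | step 9 | (3S,4R)-3-[hydroxy(4-hydroxy-3-methoxyphenyl)methyl]-4-(4-hydroxy-3-methoxybenzyl)oxolan-2-one (carbinol epimers) | COc1cc(C(O)[C@H]2C(=O)OC[C@@H]2Cc2ccc(O)c(OC)c2)ccc1O
F2 | step 9 | (3aR,9S,9aR)-7-hydroxy-9-(4-hydroxy-3-methoxyphenyl)-6-methoxy-3a,4,9,9a-tetrahydronaphtho[2,3-c]furan-1(3H)-one | COc1cc([C@H]2c3cc(O)c(OC)cc3C[C@H]3COC(=O)[C@H]23)ccc1O
F3 | step 10 | {(1S,2R,3R)-7-(OTBS)-1-[4-(OTBS)-3-methoxyphenyl]-6-methoxy-1,2,3,4-tetrahydronaphthalene-2,3-diyl}dimethanol | COc1cc([C@H]2c3cc(O[Si](C)(C)C(C)(C)C)c(OC)cc3C[C@@H](CO)[C@@H]2CO)ccc1O[Si](C)(C)C(C)(C)C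
F4 | step 16 | {(1S,2R,3R)-7-hydroxy-1-(4-hydroxy-3-methoxyphenyl)-3-(TBSO-methyl)-6-methoxy-1,2,3,4-tetrahydronaphthalen-2-yl}methyl (E)-3-(4-hydroxyphenyl)prop-2-enoate | COc1cc([C@H]2c3cc(O)c(OC)cc3C[C@@H](CO[Si](C)(C)C(C)(C)C)[C@@H]2COC(=O)/C=C/c2ccc(O)cc2)ccc1O
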